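**Retrosynthetic overview**
1. Feature: ring A of the naphthazarin (C1–C4, C4a, C8a) has oxygen on C1 and C4, the C1' stereocentre on C2 and hydrogen on C3. This is the pattern of a 3-substituted furan (furan C2/C5 = C1/C4, furan O = one quinone oxygen). Ring B (C5–C8, C4a, C8a) is a symmetric 1,4-dioxygenated benzene that can react as a benzyne across C4a–C8a.
2. Endgame in reverse: target ⇒ 5,8-bis(MOM) quinone (acetal hydrolysis) ⇒ 1-naphthols (four-electron oxidation at the free para carbon) ⇒ 1,4-epoxy-1,4-dihydronaphthalene (Lewis acid isomerisation).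
3. Key disconnection: C1–C8a and C4–C4a, an aryne–furan [4+2] between 3,6-bis(methoxymethoxy)benzyne (from its 2-silylaryl triflate) and the (R)-3-furyl isobutyrate.
4. Fragments: the silyl triflate comes from hydroquinone (MOM protection, ortho-hydroxylation, carbamate-directed silylation, triflation). The furyl ester comes from furan-3-carbaldehyde (Brown allylboration sets C1', then cross-metathesis with 2-methylbut-2-ene and acylation).
5. Ring order: ring B and the furan are bought. Ring A is the only ring made (step 9); it is aromatised in step 10 and oxidised in step 11.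

Key step: step 9

Remark: the trivial name is read as the 2-methylpropanoate (isobutyrate) of shikonin, (R) at C1', as the SMILES shows. Locants C1–C8a and C1' follow the naphthoquinone numbering of the target throughout.

**Step 1**
Reactants: 1 hydroquinone
Product: 2 1,4-bis(methoxymethoxy)benzene
Conditions: NaH (2.4 equiv), MOMCl (2.4 equiv), DMF, 0 °C → rt
Reagents that add atoms: chloromethyl methyl ether, COCCl
Why: Williamson-type O-alkylation of the bis-phenoxide with the reactive α-chloro ether should give the bis-acetal, which later serves both as protecting group and as ortho-directing group.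

**Step 2**
Reactants: 2 1,4-bis(methoxymethoxy)benzene
Product: 5 2,5-bis(methoxymethoxy)phenol, via aryllithium 3 (not isolated), via dimethyl boronate 4 (not isolated)
Conditions: n-BuLi (1.1 equiv), TMEDA, THF, 0 °C; B(OMe)3, −78 °C → rt; 30% aq H2O2, 0 °C → rt
Reagents that add atoms: hydrogen peroxide, OO (phenol oxygen of 5); trimethyl borate, COB(OC)OC (boron and methoxy groups of 4 only); n-butyllithium, [Li]CCCC (lithium of 3 only)
Why: Directed ortho-metalation (all four ring C–H positions are equivalent and each lies next to a coordinating OMOM group), borylation and peroxide-induced 1,2-aryl shift from boron to oxygen should deliver the phenol.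

**Step 3**
Reactants: 5 2,5-bis(methoxymethoxy)phenol
Product: 6 2,5-bis(methoxymethoxy)phenyl N-isopropylcarbamate
Conditions: i-PrNCO (1.5 equiv), Et3N (cat.), CH2Cl2, rt
Reagents that add atoms: isopropyl isocyanate, CC(C)N=C=O
Why: Base-catalysed addition of the phenol to the isocyanate gives an O-aryl N-monoalkylcarbamate, a strong ortho-directing group that can later be removed under mild amine conditions.

**Step 4**
Reactants: 6 2,5-bis(methoxymethoxy)phenyl N-isopropylcarbamate
Product: 10 3,6-bis(methoxymethoxy)-2-(trimethylsilyl)phenyl N-isopropylcarbamate, via N-silyl carbamate 7 (not isolated), via ortho-lithiated carbamate 8 (not isolated), via N,C-disilyl carbamate 9 (not isolated)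
Conditions: TMSOTf (1.05 equiv), TMEDA, Et2O, 0 °C → rt; n-BuLi (2 equiv), TMEDA, −78 °C; TMSCl, −78 °C → rt; aq NH4Cl/MeOH work-up
Reagents that add atoms: chlorotrimethylsilane, C[Si](C)(C)Cl (aryl silicon); trimethylsilyl triflate, C[Si](C)(C)OS(=O)(=O)C(F)(F)F (N-silyl group of 7–9 only); n-butyllithium, [Li]CCCC (lithium of 8 only)
Why: Directed ortho-metalation of the carbamate, N-silylated in situ to block E1cB loss of isocyanate, should occur at the one C–H flanked by both the carbamate and an OMOM group, TMSCl traps the aryllithium, and the labile N–Si bond is hydrolysed on neutral work-up.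

**Step 5**
Reactants: 10 3,6-bis(methoxymethoxy)-2-(trimethylsilyl)phenyl N-isopropylcarbamate
Product: 12 3,6-bis(methoxymethoxy)-2-(trimethylsilyl)phenyl trifluoromethanesulfonate, via silylphenol 11 (not isolated)
Conditions: DBU (1.5 equiv), Et2NH (1.2 equiv), MeCN, 40 °C; then PhNTf2 (1.5 equiv), rt
Reagents that add atoms: N-phenylbis(trifluoromethanesulfonimide), O=S(=O)(N(c1ccccc1)S(=O)(=O)C(F)(F)F)C(F)(F)F
Why: DBU triggers E1cB cleavage of the N–H carbamate to the phenoxide and isopropyl isocyanate (scavenged by diethylamine), and the phenoxide is sulfonylated in the same flask by the mild triflating agent, which leaves the aryl–silicon bond and the acetals untouched.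

**Step 6**
Reactants: 13 furan-3-carbaldehyde; 14 B-allyldiisopinocampheylborane made from (1S,5S)-(−)-α-pinene (commercial pentane solution)
Product: 16 (1R)-1-(furan-3-yl)but-3-en-1-ol, via borinate 15 (not isolated)
Conditions: Et2O–pentane, −78 °C; then 3 M aq NaOH, 30% H2O2, 0 °C → rt
Reagents that add atoms: none
Why: In the Brown asymmetric allylboration, the chair Zimmerman–Traxler transition state with isopinocampheyl ligands of the (−)-α-pinene series delivers allyl to the Re face of aryl and heteroaryl aldehydes, which sets C1' as R.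

**Step 7**
Reactants: 16 (1R)-1-(furan-3-yl)but-3-en-1-ol; 17 2-methylbut-2-ene
Product: 18 (1R)-1-(furan-3-yl)-4-methylpent-3-en-1-ol
Conditions: second-generation Grubbs catalyst (H2IMes)(PCy3)Cl2Ru=CHPh (3 mol %), 17 (excess, co-solvent), CH2Cl2, 35 °C
Reagents that add atoms: none
Why: Olefin cross-metathesis of a terminal alkene with excess 2-methylbut-2-ene transfers the isopropylidene unit with release of propene, tolerates free homoallylic alcohols and furans, and does not touch C1'.

**Step 8**
Reactants: 18 (1R)-1-(furan-3-yl)-4-methylpent-3-en-1-ol; 19 isobutyryl chloride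
Product: 20 (1R)-1-(furan-3-yl)-4-methylpent-3-enyl 2-methylpropanoate
Conditions: Et3N, DMAP (cat.), CH2Cl2, 0 °C → rt
Reagents that add atoms: none
Why: DMAP-catalysed O-acylation takes place at oxygen only, so the C1'–O bond and the R configuration are retained.

**Step 9**
Reactants: 12 3,6-bis(methoxymethoxy)-2-(trimethylsilyl)phenyl trifluoromethanesulfonate; 20 (1R)-1-(furan-3-yl)-4-methylpent-3-enyl 2-methylpropanoate
Product: 22 (1R)-1-[5,8-bis(methoxymethoxy)-1,4-epoxy-1,4-dihydronaphthalen-2-yl]-4-methylpent-3-enyl 2-methylpropanoate (both bridgehead diastereomers), via aryne 21 (not isolated)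
Conditions: CsF (3 equiv), MeCN, rt, 12 (1.4 equiv) added slowly; chromatography on Et3N-deactivated silica
Reagents that add atoms: none
Why: Fluoride attacks the trimethylsilyl group of 12 and the ortho triflate leaves (Kobayashi 1,2-elimination), giving aryne 21, whose strained in-plane π bond (the future C4a–C8a) is taken up by the furan diene of 20 across its C2 and C5 in a concerted suprafacial [4+2] cycloaddition. The closest known reaction type is the Diels–Alder trapping of 3,6-dialkoxybenzynes by furans to give 1,4-epoxy-1,4-dihydronaphthalenes. Ring A closes intermolecularly as a six-membered carbocycle by simultaneous formation of C1–C8a and C4–C4a, with the furan oxygen left as the 1,4-bridge. The bridgehead centres C1 and C4 form without control from the remote C1' centre, so both diastereomers are expected and are carried on together because both centres become sp2 in step 10, while C1' stays untouched since nothing present can ionise or cleave the ester. There is no regiochemical question because 21 is symmetric, so the 3-position of the furan substituent alone fixes the 2-substitution of ring A. The selectivity needed is chemoselectivity for the furan over the trisubstituted alkene (ene or [2+2] pathways), and it rests on the far higher diene reactivity of the electron-rich furan and on slow aryne release by sparingly soluble CsF, which keeps the stationary concentration of 21 low.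

**Step 10**
Reactants: 22 (1R)-1-[5,8-bis(methoxymethoxy)-1,4-epoxy-1,4-dihydronaphthalen-2-yl]-4-methylpent-3-enyl 2-methylpropanoate
Product: 23 (1R)-1-[1-hydroxy-5,8-bis(methoxymethoxy)naphthalen-2-yl]-4-methylpent-3-enyl 2-methylpropanoate; 24 the regioisomer (1R)-1-[4-hydroxy-5,8-bis(methoxymethoxy)naphthalen-2-yl]-4-methylpent-3-enyl 2-methylpropanoate (mixture, carried on together)
Conditions: Cu(OTf)2 (5 mol %), 4 Å MS, ClCH2CH2Cl, 0 °C → rt; short silica pad, used at once
Reagents that add atoms: none
Why: In this Lewis-acid-catalysed isomerisation of a 7-oxabenzonorbornadiene, Cu(OTf)2 binds the bridge oxygen, one bridgehead C–O bond ionises to an allyl/benzyl cation stabilised by the ortho OMOM group, and loss of the proton at the oxygen-bearing bridgehead aromatises ring A, so that C4–O cleavage gives 23 and C1–O cleavage gives 24.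

**Step 11**
Reactants: 23 and 24 (naphthol mixture from step 10)
Product: 26 (1R)-1-[5,8-bis(methoxymethoxy)-1,4-dioxo-1,4-dihydronaphthalen-2-yl]-4-methylpent-3-enyl 2-methylpropanoate, via naphthalene-1,4-diol 25 (not isolated)
Conditions: PhI(OAc)2 (2.2 equiv), MeCN–H2O (3:1), 0 °C
Reagents that add atoms: water, O (the second quinone oxygen)
Why: In this oxidation of a para-unsubstituted 1-naphthol, ligand exchange at the phenol oxygen, attack of water at the free para carbon and tautomerisation give hydroquinone 25, a second equivalent of oxidant takes it to the quinone, and the symmetry of ring B makes 23 and 24 converge on the single compound 26.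

**Step 12**
Reactants: 26 (1R)-1-[5,8-bis(methoxymethoxy)-1,4-dioxo-1,4-dihydronaphthalen-2-yl]-4-methylpent-3-enyl 2-methylpropanoate
Product: 27 isobutylshikonin, (1R)-1-(5,8-dihydroxy-1,4-dioxo-1,4-dihydronaphthalen-2-yl)-4-methylpent-3-enyl 2-methylpropanoate
Conditions: TFA–CH2Cl2 (1:9), 0 °C; then H2O
Reagents that add atoms: none
Why: Acid-catalysed acetal cleavage is especially easy for MOM ethers peri to a quinone carbonyl (the released phenols are chelated), while the C1' ester now sits on an electron-poor quinone ring that disfavours ionisation, so the configuration and the trisubstituted alkene should survive the short cold exposure.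

**Compound list**
1 | hydroquinone | Oc1ccc(O)cc1 | starting material
2 | 1,4-bis(methoxymethoxy)benzene | COCOc1ccc(OCOC)cc1 | intermediate
3 | 2,5-bis(methoxymethoxy)phenyllithium | [Li]c1cc(OCOC)ccc1OCOC | intermediate
4 | dimethyl [2,5-bis(methoxymethoxy)phenyl]boronate | COB(OC)c1cc(OCOC)ccc1OCOC | intermediate
5 | 2,5-bis(methoxymethoxy)phenol | COCOc1ccc(OCOC)c(O)c1 | intermediate
6 | 2,5-bis(methoxymethoxy)phenyl N-isopropylcarbamate | CC(C)NC(=O)Oc1cc(OCOC)ccc1OCOC | intermediate
7 | 2,5-bis(methoxymethoxy)phenyl N-isopropyl-N-(trimethylsilyl)carbamate | CC(C)N([Si](C)(C)C)C(=O)Oc1cc(OCOC)ccc1OCOC | intermediate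
8 | 2-lithio-3,6-bis(methoxymethoxy)phenyl N-isopropyl-N-(trimethylsilyl)carbamate | CC(C)N([Si](C)(C)C)C(=O)Oc1c([Li])c(OCOC)ccc1OCOC | intermediate
9 | 3,6-bis(methoxymethoxy)-2-(trimethylsilyl)phenyl N-isopropyl-N-(trimethylsilyl)carbamate | CC(C)N([Si](C)(C)C)C(=O)Oc1c([Si](C)(C)C)c(OCOC)ccc1OCOC | intermediate
10 | 3,6-bis(methoxymethoxy)-2-(trimethylsilyl)phenyl N-isopropylcarbamate | CC(C)NC(=O)Oc1c([Si](C)(C)C)c(OCOC)ccc1OCOC | intermediate
11 | 3,6-bis(methoxymethoxy)-2-(trimethylsilyl)phenol | Oc1c([Si](C)(C)C)c(OCOC)ccc1OCOC | intermediate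
12 | 3,6-bis(methoxymethoxy)-2-(trimethylsilyl)phenyl trifluoromethanesulfonate | COCOc1ccc(OCOC)c(OS(=O)(=O)C(F)(F)F)c1[Si](C)(C)C | intermediate
13 | furan-3-carbaldehyde | O=Cc1ccoc1 | starting material
14 | B-allyldiisopinocampheylborane, (−)-α-pinene series | C=CCB([C@H]1C[C@H]2C[C@@H]([C@@H]1C)C2(C)C)[C@H]1C[C@H]2C[C@@H]([C@@H]1C)C2(C)C | starting material
15 | (1R)-1-(furan-3-yl)but-3-enyl diisopinocampheylborinate | C=CC[C@@H](OB([C@H]1C[C@H]2C[C@@H]([C@@H]1C)C2(C)C)[C@H]1C[C@H]2C[C@@H]([C@@H]1C)C2(C)C)c1ccoc1 | intermediate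
16 | (1R)-1-(furan-3-yl)but-3-en-1-ol | C=CC[C@@H](O)c1ccoc1 | intermediate
17 | 2-methylbut-2-ene | CC=C(C)C | starting material
18 | (1R)-1-(furan-3-yl)-4-methylpent-3-en-1-ol | CC(C)=CC[C@@H](O)c1ccoc1 | intermediate
19 | isobutyryl chloride | CC(C)C(Cl)=O | starting material
20 | (1R)-1-(furan-3-yl)-4-methylpent-3-enyl 2-methylpropanoate | CC(C)=CC[C@@H](OC(=O)C(C)C)c1ccoc1 | intermediate
21 | 3,6-bis(methoxymethoxy)benzyne | COCOC1=CC=C(OCOC)C#C1 | intermediate
22 | (1R)-1-[5,8-bis(methoxymethoxy)-1,4-epoxy-1,4-dihydronaphthalen-2-yl]-4-methylpent-3-enyl 2-methylpropanoate (bridgeheads: both diastereomers) | CC(C)=CC[C@@H](OC(=O)C(C)C)C1=CC2OC1c1c(OCOC)ccc(OCOC)c12 | intermediate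
23 | (1R)-1-[1-hydroxy-5,8-bis(methoxymethoxy)naphthalen-2-yl]-4-methylpent-3-enyl 2-methylpropanoate | CC(C)=CC[C@@H](OC(=O)C(C)C)c1ccc2c(OCOC)ccc(OCOC)c2c1O | intermediate
24 | (1R)-1-[4-hydroxy-5,8-bis(methoxymethoxy)naphthalen-2-yl]-4-methylpent-3-enyl 2-methylpropanoate | CC(C)=CC[C@@H](OC(=O)C(C)C)c1cc(O)c2c(OCOC)ccc(OCOC)c2c1 | intermediate
25 | (1R)-1-[1,4-dihydroxy-5,8-bis(methoxymethoxy)naphthalen-2-yl]-4-methylpent-3-enyl 2-methylpropanoate | CC(C)=CC[C@@H](OC(=O)C(C)C)c1cc(O)c2c(OCOC)ccc(OCOC)c2c1O | intermediate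
26 | (1R)-1-[5,8-bis(methoxymethoxy)-1,4-dioxo-1,4-dihydronaphthalen-2-yl]-4-methylpent-3-enyl 2-methylpropanoate | CC(C)=CC[C@@H](OC(=O)C(C)C)C1=CC(=O)c2c(OCOC)ccc(OCOC)c2C1=O | intermediate
27 | isobutylshikonin | CC(C)=CC[C@@H](OC(=O)C(C)C)C1=CC(=O)c2c(O)ccc(O)c2C1=O | target

**Step count**
Total step count: 12. Longest linear sequence: 9 steps (steps 1–5, then 9–12). The furan branch contributes 3 steps before the union.

**Steps most likely to fail**

(a) Step 10, bridge opening.
- What may go wrong: the Lewis acid may ionise the C1'–O bond as well as the bridge. In the isomer whose new hydroxyl lies ortho to the side chain, loss of isobutyrate through an ortho-quinone methide would erode the configuration at C1' or remove the ester. Acetal loss from ring B and capture of the allyl cation by the prenyl alkene are further drains.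
- Fallback: carry C1' through the acid and oxidation stages with a poor leaving group and acylate afterwards. The fallback sets out from 18.
- TBSCl/imidazole gives tert-butyl{[(1R)-1-(furan-3-yl)-4-methylpent-3-enyl]oxy}dimethylsilane F1.
- Cycloaddition with 12 and CsF gives the silyl ether of (1R)-1-[5,8-bis(methoxymethoxy)-1,4-epoxy-1,4-dihydronaphthalen-2-yl]-4-methylpent-3-en-1-ol F2.
- Cu(OTf)2 opening gives 2-[(1R)-1-(tert-butyldimethylsilyloxy)-4-methylpent-3-enyl]-5,8-bis(methoxymethoxy)naphthalen-1-ol F3 and its 3-substituted isomer 3-[(1R)-1-(tert-butyldimethylsilyloxy)-4-methylpent-3-enyl]-5,8-bis(methoxymethoxy)naphthalen-1-ol F4.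
- PhI(OAc)2 in aqueous MeCN converts both into 2-[(1R)-1-(tert-butyldimethylsilyloxy)-4-methylpent-3-enyl]-5,8-bis(methoxymethoxy)naphthalene-1,4-dione F5.
- HF·pyridine releases 2-[(1R)-1-hydroxy-4-methylpent-3-enyl]-5,8-bis(methoxymethoxy)naphthalene-1,4-dione F6.
- Acylation of F6 with 19 (Et3N, DMAP) comes back to the route at 26. The phenols are still masked at that point, so only the side-chain oxygen can be acylated.

(b) Step 9, key cycloaddition.
- What may go wrong: the aryne may be consumed by ene or [2+2] reaction at the trisubstituted alkene of 20 or of the adduct, or by self-reaction, leaving the chiral furan unconverted.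
- Fallback: keep the same cycloaddition but postpone the prenyl alkene. The fallback sets out from 16.
- Acylation with 19 gives (1R)-1-(furan-3-yl)but-3-enyl 2-methylpropanoate F7, whose monosubstituted alkene is a much poorer ene partner.
- Cycloaddition with 12 and CsF gives (1R)-1-[5,8-bis(methoxymethoxy)-1,4-epoxy-1,4-dihydronaphthalen-2-yl]but-3-enyl 2-methylpropanoate F8.
- Cu(OTf)2 opening gives (1R)-1-[1-hydroxy-5,8-bis(methoxymethoxy)naphthalen-2-yl]but-3-enyl 2-methylpropanoate F9 and (1R)-1-[4-hydroxy-5,8-bis(methoxymethoxy)naphthalen-2-yl]but-3-enyl 2-methylpropanoate F10.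
- PhI(OAc)2 oxidation gives (1R)-1-[5,8-bis(methoxymethoxy)-1,4-dioxo-1,4-dihydronaphthalen-2-yl]but-3-enyl 2-methylpropanoate F11.
- Only at this stage is the strained bridged alkene gone, so cross-metathesis with 17 under the second-generation Grubbs catalyst is run here. It comes back to the route at 26.

(c) Step 12, release of the naphthazarin.
- What may go wrong: acid may add to the trisubstituted alkene. Solvolysis at C1' may occur through the naphthazarin tautomer that places the side chain on the electron-rich ring. The product may also oligomerise.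
- Fallback: exchange the acetals for silyl ethers under buffered, non-protic conditions and free the phenols with fluoride. The fallback sets out from 26.
- TESOTf with 2,2'-bipyridyl in MeCN at 0 °C converts the aryl MOM ethers into (1R)-1-[1,4-dioxo-5,8-bis(triethylsilyloxy)-1,4-dihydronaphthalen-2-yl]-4-methylpent-3-enyl 2-methylpropanoate F12.
- KF buffered with AcOH in THF at 0 °C cleaves the silyl ethers and comes back to the route at 27.

**Further compounds**
F1 | step 10 | tert-butyl{[(1R)-1-(furan-3-yl)-4-methylpent-3-enyl]oxy}dimethylsilane | CC(C)=CC[C@@H](O[Si](C)(C)C(C)(C)C)c1ccoc1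
F2 | step 10 | tert-butyldimethylsilyl ether of (1R)-1-[5,8-bis(methoxymethoxy)-1,4-epoxy-1,4-dihydronaphthalen-2-yl]-4-methylpent-3-en-1-ol | CC(C)=CC[C@@H](O[Si](C)(C)C(C)(C)C)C1=CC2OC1c1c(OCOC)ccc(OCOC)c12
F3 | step 10 | 2-[(1R)-1-(tert-butyldimethylsilyloxy)-4-methylpent-3-enyl]-5,8-bis(methoxymethoxy)naphthalen-1-ol | CC(C)=CC[C@@H](O[Si](C)(C)C(C)(C)C)c1ccc2c(OCOC)ccc(OCOC)c2c1O
F4 | step 10 | 3-[(1R)-1-(tert-butyldimethylsilyloxy)-4-methylpent-3-enyl]-5,8-bis(methoxymethoxy)naphthalen-1-ol | CC(C)=CC[C@@H](O[Si](C)(C)C(C)(C)C)c1cc(O)c2c(OCOC)ccc(OCOC)c2c1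
F5 | step 10 | 2-[(1R)-1-(tert-butyldimethylsilyloxy)-4-methylpent-3-enyl]-5,8-bis(methoxymethoxy)naphthalene-1,4-dione | CC(C)=CC[C@@H](O[Si](C)(C)C(C)(C)C)C1=CC(=O)c2c(OCOC)ccc(OCOC)c2C1=O
F6 | step 10 | 2-[(1R)-1-hydroxy-4-methylpent-3-enyl]-5,8-bis(methoxymethoxy)naphthalene-1,4-dione | CC(C)=CC[C@@H](O)C1=CC(=O)c2c(OCOC)ccc(OCOC)c2C1=O
F7 | step 9 | (1R)-1-(furan-3-yl)but-3-enyl 2-methylpropanoate | C=CC[C@@H](OC(=O)C(C)C)c1ccoc1
F8 | step 9 | (1R)-1-[5,8-bis(methoxymethoxy)-1,4-epoxy-1,4-dihydronaphthalen-2-yl]but-3-enyl 2-methylpropanoate | C=CC[C@@H](OC(=O)C(C)C)C1=CC2OC1c1c(OCOC)ccc(OCOC)c12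
F9 | step 9 | (1R)-1-[1-hydroxy-5,8-bis(methoxymethoxy)naphthalen-2-yl]but-3-enyl 2-methylpropanoate | C=CC[C@@H](OC(=O)C(C)C)c1ccc2c(OCOC)ccc(OCOC)c2c1O
F10 | step 9 | (1R)-1-[4-hydroxy-5,8-bis(methoxymethoxy)naphthalen-2-yl]but-3-enyl 2-methylpropanoate | C=CC[C@@H](OC(=O)C(C)C)c1cc(O)c2c(OCOC)ccc(OCOC)c2c1
F11 | step 9 | (1R)-1-[5,8-bis(methoxymethoxy)-1,4-dioxo-1,4-dihydronaphthalen-2-yl]but-3-enyl 2-methylpropanoate | C=CC[C@@H](OC(=O)C(C)C)C1=CC(=O)c2c(OCOC)ccc(OCOC)c2C1=O
F12 | step 12 | (1R)-1-[1,4-dioxo-5,8-bis(triethylsilyloxy)-1,4-dihydronaphthalen-2-yl]-4-methylpent-3-enyl 2-methylpropanoate | CC(C)=CC[C@@H](OC(=O)C(C)C)C1=CC(=O)c2c(O[Si](CC)(CC)CC)ccc(O[Si](CC)(CC)CC)c2C1=O
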